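**Retrosynthetic overview**
- Numbering: ring A is C1 (OH), C2 (O-aryl), C3-H, C4-H, C5 (Br), C6 (Br). Ring B is C1' (O), C2' (Br), C4' (Br).
- Feature: C5 and C4' are para and C2' is ortho to the bridging ether oxygen, while C6 is ortho only to the C1 oxygen. Without bromine the skeleton is commercial 2-phenoxyphenol.
- Last disconnection: the C1 O–C(O)NEt2 bond. The phenol is released from its N,N-diethylcarbamate.
- Key disconnection: the C5–Br, C4'–Br and C2'–Br bonds are cut together. This is an electrophilic tribromination of the 6-bromo carbamate, in which the acylated C1 oxygen is muted and the ether oxygen directs.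
- C6–Br goes back to carbamate-directed ortho-lithiation and bromination of 2-phenoxyphenyl diethylcarbamate. Both rings and the C–O–C bridge are bought, so no ring is formed.

Key step: step 3

Remark: the target has no stereocentre and the diaryl ether rotates freely, so no stereocontrol is needed and the SMILES carry no stereo descriptors.

**Step 1**
Reactants: 1 2-phenoxyphenol; 2 N,N-diethylcarbamoyl chloride
Product: 4 2-phenoxyphenyl N,N-diethylcarbamate, via sodium 2-phenoxyphenolate 3 (not isolated)
Conditions: NaH (1.2 equiv), THF, 0 °C; then 2 (1.2 equiv), 0 °C → rt
Reagents that add atoms: N,N-diethylcarbamoyl chloride, CCN(CC)C(=O)Cl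
Why: O-carbamoylation by nucleophilic acyl substitution, in which the preformed phenolate 3 is the only nucleophile present and displaces chloride from 2, while the diaryl ether is inert to NaH.

**Step 2**
Reactants: 4 2-phenoxyphenyl N,N-diethylcarbamate; 5 1,2-dibromo-1,1,2,2-tetrachloroethane
Product: 7 2-bromo-6-phenoxyphenyl N,N-diethylcarbamate, via C6-aryllithium 6 (not isolated)
Conditions: s-BuLi (1.15 equiv), TMEDA (1.15 equiv), THF, −78 °C, 1 h; then 5 (1.3 equiv) in THF, added quickly, −78 °C → rt; aq NH4Cl
Reagents that add atoms: 1,2-dibromo-1,1,2,2-tetrachloroethane, ClC(Cl)(Br)C(Cl)(Cl)Br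
Why: Directed ortho-metalation, in which the carbamate carbonyl binds s-BuLi·TMEDA and delivers it to C6–H, the only C–H ortho to this strong directing group (C2 is blocked and the ether oxygen directs far more weakly), the diethylcarbamate resists anionic ortho-Fries migration at −78 °C, and halophilic attack of 6 on 5 transfers bromine with loss of bromide and tetrachloroethene.

**Step 3**
Reactants: 7 2-bromo-6-phenoxyphenyl N,N-diethylcarbamate; 8 bromine
Product: 12 2,3-dibromo-6-(2,4-dibromophenoxy)phenyl N,N-diethylcarbamate, via 6,4'-dibromide 9 (not isolated), via 6,2',4'-tribromide 10 (not isolated), via 5,6,4'-tribromide 11 (not isolated)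
Conditions: Br2 (3.1 equiv, in three portions), AcOH, dark, 20 → 55 °C; FeBr3 (5 mol %) with the last portion; HPLC control; aq NaHSO3 quench
Reagents that add atoms: bromine, BrBr
Why: Each C–Br bond forms by electrophilic aromatic substitution, in which polarised Br2 (activated by FeBr3 for the slowest event) attacks the ring, the arenium cation is stabilised by a lone pair of the bridging oxygen, and loss of a proton gives HBr. The closest known reactions are the stepwise para-then-ortho bromination of diphenyl ether up to its 2,2',4,4'-tetrabromide, the bromination of guaiacol esters para to the methoxy group, and the bromination of 3-bromoanisole para to oxygen next to the bromine. No ring closes and no stereocentre forms. The unsubstituted ring B should react first at C4' to give 9, and the next two events, at C2' (ortho to O, meta to one Br) and at C5 (para to O, ortho to C6–Br, meta to the carbamate oxygen), are judged close in rate, so 10 and 11 may both lie on the path and both lead to 12. On ring A the step needs C5 over C3 and C4: C4 is para only to the acylated oxygen, whose lone pair is engaged by the carbamate carbonyl, and is meta to both the ether oxygen and C6–Br, while C3 is the crowded ortho site of an aryl ether and should lose to the para site, which C6–Br also favours as an ortho/para director. The step must also stop at three new bromines, and here the only activated site left, C6', is ortho to oxygen and meta to two bromines and so clearly less reactive than C5 or C2', a gap that the limited bromine charge exploits.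

**Step 4**
Reactants: 12 2,3-dibromo-6-(2,4-dibromophenoxy)phenyl N,N-diethylcarbamate
Product: 14 2,3-dibromo-6-(2,4-dibromophenoxy)phenol, via potassium phenolate 13 (not isolated)
Conditions: KOH (10 equiv), EtOH/H2O 4:1, reflux, N2; then 2 M HCl to pH 2
Reagents that add atoms: none
Why: Base hydrolysis of an aryl carbamate (addition–elimination at the carbonyl with acyl–oxygen cleavage), in which hydroxide adds to the carbamate carbon and the bromine-stabilised phenolate 13 leaves, the carbamic acid salt breaks down to diethylamine and carbonate, the unactivated aryl bromides and the diaryl ether should not undergo substitution at about 80 °C, and acidification gives the free phenol 14.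

**Compound list**
1 | 2-phenoxyphenol | Oc1ccccc1Oc1ccccc1 | starting material
2 | N,N-diethylcarbamoyl chloride | CCN(CC)C(=O)Cl | starting material
3 | sodium 2-phenoxyphenolate | [Na+].[O-]c1ccccc1Oc1ccccc1 | intermediate
4 | 2-phenoxyphenyl N,N-diethylcarbamate | CCN(CC)C(=O)Oc1ccccc1Oc1ccccc1 | intermediate
5 | 1,2-dibromo-1,1,2,2-tetrachloroethane | ClC(Cl)(Br)C(Cl)(Cl)Br | starting material
6 | 2-lithio-6-phenoxyphenyl N,N-diethylcarbamate | CCN(CC)C(=O)Oc1c([Li])cccc1Oc1ccccc1 | intermediate
7 | 2-bromo-6-phenoxyphenyl N,N-diethylcarbamate | CCN(CC)C(=O)Oc1c(Br)cccc1Oc1ccccc1 | intermediate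
8 | bromine | BrBr | starting material
9 | 2-bromo-6-(4-bromophenoxy)phenyl N,N-diethylcarbamate | CCN(CC)C(=O)Oc1c(Br)cccc1Oc1ccc(Br)cc1 | intermediate
10 | 2-bromo-6-(2,4-dibromophenoxy)phenyl N,N-diethylcarbamate | CCN(CC)C(=O)Oc1c(Br)cccc1Oc1ccc(Br)cc1Br | intermediate
11 | 2,3-dibromo-6-(4-bromophenoxy)phenyl N,N-diethylcarbamate | CCN(CC)C(=O)Oc1c(Br)c(Br)ccc1Oc1ccc(Br)cc1 | intermediate
12 | 2,3-dibromo-6-(2,4-dibromophenoxy)phenyl N,N-diethylcarbamate | CCN(CC)C(=O)Oc1c(Br)c(Br)ccc1Oc1ccc(Br)cc1Br | intermediate
13 | potassium 2,3-dibromo-6-(2,4-dibromophenoxy)phenolate | [K+].[O-]c1c(Oc2ccc(Br)cc2Br)ccc(Br)c1Br | intermediate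
14 | 2,3-dibromo-6-(2,4-dibromophenoxy)phenol | Oc1c(Oc2ccc(Br)cc2Br)ccc(Br)c1Br | target

Total step count: 4
Longest linear sequence: 4

**Steps most likely to fail**

**Step 3.**
- Risk: the sites may not be told apart well enough. Attack could occur at C3 or C4 of ring A, a fourth substitution at C6' could begin before C5 has reacted, or the reaction could stall after two new bromines. Each case gives closely related bromides that are hard to separate.
- Fallback: it sets out from 7 and comes back at 12. It removes the ring A regiochemistry from the electrophilic step and sets C5–Br by carbanion chemistry.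
- LDA (1.1 equiv, THF, −78 °C) removes C5–H, the ring A proton acidified by the neighbouring bromine. This gives 2-bromo-3-lithio-6-phenoxyphenyl N,N-diethylcarbamate F1.
- F1 may persist, or it may isomerise by halogen dance to the carbamate-chelated 3-bromo-2-lithio-6-phenoxyphenyl N,N-diethylcarbamate F2.
- Either aryllithium gives the same 2,3-dibromo-6-phenoxyphenyl N,N-diethylcarbamate F3 on quench with 5.
- Ring A then carries two bromines and an acylated oxygen. Br2 (2.05 equiv, AcOH) should therefore touch only ring B, first at C4' (giving 11) and then at C2', which leads to 12.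

**Step 2.**
- Risk: the carbamoyl group may migrate by anionic ortho-Fries rearrangement if the cooling lapses. Lithiation beside the ether oxygen may compete. Lithium–bromine exchange between the aryllithium and the freshly formed bromide may scramble the halogen.
- Fallback: it sets out from 1, comes back at 7, and uses no organolithium.
- Amine-mediated ortho-bromination of the free phenol (NBS 1.0 equiv, i-Pr2NH 10 mol %, CH2Cl2, 0 °C) relays bromine to the carbon next to the hydrogen-bonded O–H rather than to the para carbon C4. The phenol ring is far more reactive than ring B. This gives 2-bromo-6-phenoxyphenol F4.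
- Deprotonation with NaH gives sodium 2-bromo-6-phenoxyphenolate F5, and acylation with 2 as in step 1 gives 7.

**Step 4.**
- Risk: acyl substitution may be slow at a tertiary carbamate flanked by two ortho substituents, so long heating in strong base would be needed.
- During that heating the liberated phenolate may displace the C2' bromine with closure of a dioxin ring. The aryl group may shift between the two oxygens in a Smiles-type process. Bromine may also be lost.
- Fallback: it sets out from 12 and comes back at 14. It replaces hydrolysis by reductive cleavage under neutral conditions.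
- Cp2Zr(H)Cl (slight excess, THF, rt) transfers hydride to the carbamate carbonyl, the aryloxide is expelled from the tetrahedral adduct, and aqueous work-up gives 14. This is a known way to turn aryl O-carbamates into phenols, and it leaves aryl bromides and diaryl ethers alone.
- The fallback makes no compound outside the list (entry F0).

**Further compounds**
F1 | step 3 | 2-bromo-3-lithio-6-phenoxyphenyl N,N-diethylcarbamate | CCN(CC)C(=O)Oc1c(Br)c([Li])ccc1Oc1ccccc1
F2 | step 3 | 3-bromo-2-lithio-6-phenoxyphenyl N,N-diethylcarbamate | CCN(CC)C(=O)Oc1c([Li])c(Br)ccc1Oc1ccccc1
F3 | step 3 | 2,3-dibromo-6-phenoxyphenyl N,N-diethylcarbamate | CCN(CC)C(=O)Oc1c(Br)c(Br)ccc1Oc1ccccc1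
F4 | step 2 | 2-bromo-6-phenoxyphenol | Oc1c(Br)cccc1Oc1ccccc1
F5 | step 2 | sodium 2-bromo-6-phenoxyphenolate | [Na+].[O-]c1c(Br)cccc1Oc1ccccc1
F0 | step 4 | none | none
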